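**Retrosynthetic overview**
- 10 ⇐ 9: oxidative cleavage of the tetrasubstituted cyclohexene C=C to the two ketones (last step).
- 9 ⇐ 8: the only ring formed, the 1,2-dioxane, by intramolecular peroxy-Michael addition of the C6 hydroperoxide to the (E)-2-methyl-2-enoate (O–C3 bond), run under a chiral Brønsted base so that C3 and C2 are set in the ring closure.
- 8 ⇐ 6: Markovnikov radical hydroperoxidation of the C5=C6 alkene (C6–OO bond). C6 is formed racemic; its two epimers are separated as diastereomers after ring closure.
- 6 ⇐ 1 + 2 + 5: Wittig olefination of dihydro-β-ionone, then cross-metathesis with methyl methacrylate.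
- Ring order: the cyclohexene is bought in 1, the dioxane is closed in step 4, the cyclohexene is opened in step 5.

**Notes before the steps**
- Assumption (numbering): C1 = ester carbon, C2 = CH(CH3), C3–C6 = ring carbons, C7 onward = side chain; the target is (2S,3S,6R).
- The same spatial arrangement at C6 is called 6R in 8 and 10 but 6S in 9, because only the CIP priorities of C5 and C7 change.
- Step 4 has a theoretical ceiling of 50 %: only (6R)-8 leads to 9. This is accepted because setting C6 enantioselectively would cost about four more steps.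
- Catalyst for step 4 (called "BIMP-urea" below): 1-[3,5-bis(trifluoromethyl)phenyl]-3-[3,3-dimethyl-1-[[tris(4-methoxyphenyl)-λ5-phosphanylidene]amino]butan-2-yl]urea, SMILES CC(C)(C)C(CN=P(c1ccc(OC)cc1)(c1ccc(OC)cc1)c1ccc(OC)cc1)NC(=O)Nc1cc(C(F)(F)F)cc(C(F)(F)F)c1. It is made from tert-leucine (both antipodes are commercial) and used free of residual phosphine. The sense of induction cannot be predicted, so the antipode that gives the 3S series is chosen by experiment.

**Step 1**
Reactants: 1 dihydro-β-ionone [4-(2,6,6-trimethylcyclohex-1-en-1-yl)butan-2-one]; 2 (but-3-en-1-yl)triphenylphosphonium bromide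
Product: 4 2-(3-methylhepta-3,6-dien-1-yl)-1,3,3-trimethylcyclohex-1-ene, via butenylidene phosphorane 3 (not isolated)
Conditions: 2 (1.5 equiv), NaN(SiMe3)2 (1.45 equiv), THF, 0 °C; then 1, 0 °C → 45 °C
Reagents that add atoms: none
Why: Wittig olefination of a methyl ketone with a non-stabilised ylide; the E/Z mixture at the new trisubstituted alkene does not matter because both isomers give the same C6 radical in step 3.

**Step 2**
Reactants: 4 2-(3-methylhepta-3,6-dien-1-yl)-1,3,3-trimethylcyclohex-1-ene; 5 methyl methacrylate
Product: 6 methyl (2E)-2,6-dimethyl-8-(2,6,6-trimethylcyclohex-1-en-1-yl)octa-2,5-dienoate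
Conditions: 5 (10 equiv), second-generation Hoveyda–Grubbs catalyst RuCl2(H2IMes)(=CH-C6H4-2-OiPr) (5 mol%), 1,4-benzoquinone (10 mol%), CH2Cl2, 40 °C
Reagents that add atoms: none
Why: Olefin cross-metathesis of the monosubstituted alkene with excess methacrylate gives the thermodynamic (E)-trisubstituted enoate with loss of ethene, the tri- and tetrasubstituted alkenes being inert to the ruthenium carbene and benzoquinone suppressing hydride-mediated migration of the skipped diene.

**Step 3**
Reactants: 6 methyl (2E)-2,6-dimethyl-8-(2,6,6-trimethylcyclohex-1-en-1-yl)octa-2,5-dienoate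
Product: 8 methyl (2E)-6-hydroperoxy-2,6-dimethyl-8-(2,6,6-trimethylcyclohex-1-en-1-yl)oct-2-enoate, via triethylsilyl peroxide 7 (not isolated)
Conditions: Co(thd)2 [bis(2,2,6,6-tetramethylheptane-3,5-dionato)cobalt] (5 mol%), O2 (1 atm), Et3SiH (2 equiv), ClCH2CH2Cl, rt; then HCl (cat.), MeOH, 0 °C, 10 min
Reagents that add atoms: dioxygen, O=O; triethylsilane, CC[SiH](CC)CC (its silicon stays only in 7; 8 keeps one hydrogen from it)
Why: Mukaiyama–Isayama hydroperoxysilylation, in which hydrogen-atom transfer from the cobalt hydride to the electron-rich C5=C6 bond gives the tertiary C6 radical (Markovnikov), O2 trapping and silyl transfer give 7, and base-free acid methanolysis frees the hydroperoxide without triggering ring closure; the conjugated ester and the hindered tetrasubstituted ring alkene react much more slowly, and C6 is formed racemic.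

**Step 4**
Reactants: 8 methyl (2E)-6-hydroperoxy-2,6-dimethyl-8-(2,6,6-trimethylcyclohex-1-en-1-yl)oct-2-enoate (racemic)
Product: 9 methyl (2S)-2-[(3S,6S)-6-methyl-6-[2-(2,6,6-trimethylcyclohex-1-en-1-yl)ethyl]-1,2-dioxan-3-yl]propanoate
Conditions: BIMP-urea (10 mol%), toluene, 0 °C, 24–48 h; filtration through silica, then chromatography to remove the C6-epimer
Reagents that add atoms: none
Why: Proposed new method: the iminophosphorane deprotonates the hydroperoxide (far more acidic than the alcohols such catalysts already engage) while the urea binds the ester carbonyl, so the peroxide anion adds 6-exo-trig to one enantiotopic face of the enoate inside a chiral ion pair and the ester enolate is protonated at once by the iminophosphoranium (faster than 3-exo closure to a glycidic ester), which sets C3 as S under catalyst control and C2 as S by protonation anti to ring C4 in the allylic-strain-minimised enolate, while C6 is untouched so that (6R)-8 gives 9 and (6S)-8 gives the separable C6-epimer; the closest known reaction types are the bifunctional-iminophosphorane-catalysed enantioselective intramolecular oxa-Michael addition of alcohols to α,β-unsaturated esters and the diethylamine/trifluoroethanol peroxy-Michael ring closure of hydroperoxy enoates to 1,2-dioxanes.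

**Step 5**
Reactants: 9 methyl (2S)-2-[(3S,6S)-6-methyl-6-[2-(2,6,6-trimethylcyclohex-1-en-1-yl)ethyl]-1,2-dioxan-3-yl]propanoate
Product: 10 diacarperoxide B, methyl (2S)-2-[(3S,6R)-6-(4,4-dimethyl-3,8-dioxononyl)-6-methyl-1,2-dioxan-3-yl]propanoate
Conditions: RuCl3·xH2O (5 mol%), NaIO4 (3 equiv), EtOAc/MeCN/H2O, 0 °C
Reagents that add atoms: sodium periodate, [Na+].[O-]I(=O)(=O)=O (oxygen delivered through RuO4 formed in the flask)
Why: RuO4-mediated oxidative cleavage (RuCl3/NaIO4 protocol) of the only remaining and most electron-rich C=C bond turns the tetrasubstituted cyclohexene into the two ketones, while the dialkyl peroxide, the ester and the three stereocentres (no base, short time at 0 °C) are untouched.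

**Compound list**
1 | dihydro-β-ionone, 4-(2,6,6-trimethylcyclohex-1-en-1-yl)butan-2-one | CC(=O)CCC1=C(C)CCCC1(C)C | starting material
2 | (but-3-en-1-yl)triphenylphosphonium bromide | [Br-].C=CCC[P+](c1ccccc1)(c1ccccc1)c1ccccc1 | starting material
3 | (but-3-en-1-ylidene)triphenyl-λ5-phosphane, ylide formed in the flask | C=CCC=P(c1ccccc1)(c1ccccc1)c1ccccc1 | intermediate
4 | 2-(3-methylhepta-3,6-dien-1-yl)-1,3,3-trimethylcyclohex-1-ene, E/Z mixture at the trisubstituted alkene | C=CCC=C(C)CCC1=C(C)CCCC1(C)C | intermediate
5 | methyl methacrylate, methyl 2-methylprop-2-enoate | COC(=O)C(C)=C | starting material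
6 | methyl (2E)-2,6-dimethyl-8-(2,6,6-trimethylcyclohex-1-en-1-yl)octa-2,5-dienoate, E/Z mixture at C5 | COC(=O)/C(C)=C/CC=C(C)CCC1=C(C)CCCC1(C)C | intermediate
7 | methyl (2E)-2,6-dimethyl-6-[(triethylsilyl)peroxy]-8-(2,6,6-trimethylcyclohex-1-en-1-yl)oct-2-enoate, racemic, formed in the flask | COC(=O)/C(C)=C/CCC(C)(OO[Si](CC)(CC)CC)CCC1=C(C)CCCC1(C)C | intermediate
8 | methyl (2E)-6-hydroperoxy-2,6-dimethyl-8-(2,6,6-trimethylcyclohex-1-en-1-yl)oct-2-enoate, racemic at C6 | COC(=O)/C(C)=C/CCC(C)(OO)CCC1=C(C)CCCC1(C)C | intermediate
9 | methyl (2S)-2-[(3S,6S)-6-methyl-6-[2-(2,6,6-trimethylcyclohex-1-en-1-yl)ethyl]-1,2-dioxan-3-yl]propanoate | COC(=O)[C@@H](C)[C@@H]1CC[C@](C)(CCC2=C(C)CCCC2(C)C)OO1 | intermediate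
10 | diacarperoxide B, methyl (2S)-2-[(3S,6R)-6-(4,4-dimethyl-3,8-dioxononyl)-6-methyl-1,2-dioxan-3-yl]propanoate | COC(=O)[C@@H](C)[C@@H]1CC[C@](C)(CCC(=O)C(C)(C)CCCC(C)=O)OO1 | target

**Totals**
Total step count: 5. Longest linear sequence: 5.

**Steps most likely to fail, with fallbacks**

Step 4 (highest risk). The catalyst class has not been used with hydroperoxides or with α-methyl enoates. Possible failures are low conversion, closure of the enolate to the glycidic ester with loss of the C6 alkoxide, poor control at C2, and oxidation of the catalyst; a urea rather than a thiourea and a phosphine-free catalyst are chosen for the last reason. Half of racemic 8 necessarily ends as the C6-epimer.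
Fallback, from 8 back to 9: stereocontrol is moved from the catalyst to a resolution. Compound 8 is cyclised under the established achiral conditions (Et2NH, CF3CH2OH, rt) to the mixture of racemic diastereomers of methyl 2-[6-methyl-6-[2-(2,6,6-trimethylcyclohex-1-en-1-yl)ethyl]-1,2-dioxan-3-yl]propanoate F1. The racemic (2S*,3S*,6S*) diastereomer is isolated on silica and resolved by preparative HPLC on an amylose tris(3,5-dimethylphenylcarbamate) phase, which returns 9.

Step 3. Hydrogen-atom transfer may not be selective enough for C5=C6; competing sites are the enoate, the ring alkene and the bis-allylic C4–H. Over-reduction to the tertiary alcohol is also possible.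
Fallback, from 1 back to 7: the radical precursor is changed to a 1,1-disubstituted alkene, the fastest substrate class for this peroxidation and one without a bis-allylic position. Compound 1 is converted (LiN(iPr)2, THF, −78 °C; then PhNTf2) into the kinetic enol triflate 4-(2,6,6-trimethylcyclohex-1-en-1-yl)but-1-en-2-yl trifluoromethanesulfonate F2. Coupling with but-3-enylmagnesium bromide under Fe(acac)3 catalysis (THF, −30 °C) gives 2-(3-methylidenehept-6-en-1-yl)-1,3,3-trimethylcyclohex-1-ene F3. Cross-metathesis of its monosubstituted alkene with 5, as in step 2, gives methyl (2E)-2-methyl-6-methylidene-8-(2,6,6-trimethylcyclohex-1-en-1-yl)oct-2-enoate F4. Its Co(thd)2/O2/Et3SiH peroxidation puts hydrogen on the exocyclic CH2 and gives the same silyl peroxide 7.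

Step 2. The skipped diene may isomerise into conjugation under ruthenium hydrides, or the metathesis may stall with the hindered methacrylate partner.
Fallback, from 1 back to 6: the enoate is built by Wittig chemistry instead. Compound 1 reacts with the ylide from [2-(1,3-dioxolan-2-yl)ethyl]triphenylphosphonium bromide (NaN(SiMe3)2, THF) to give 2-[3-methyl-5-(2,6,6-trimethylcyclohex-1-en-1-yl)pent-2-en-1-yl]-1,3-dioxolane F5. Mild hydrolysis (1 M HCl, THF, rt) gives 4-methyl-6-(2,6,6-trimethylcyclohex-1-en-1-yl)hex-3-enal F6. This is used at once with methyl 2-(triphenyl-λ5-phosphanylidene)propanoate (CH2Cl2, rt) to give 6 with the (2E) geometry.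

**Further compounds**
F1 | step 4 | methyl 2-[6-methyl-6-[2-(2,6,6-trimethylcyclohex-1-en-1-yl)ethyl]-1,2-dioxan-3-yl]propanoate, mixture of the racemic diastereomers | COC(=O)C(C)C1CCC(C)(CCC2=C(C)CCCC2(C)C)OO1
F2 | step 3 | 4-(2,6,6-trimethylcyclohex-1-en-1-yl)but-1-en-2-yl trifluoromethanesulfonate | C=C(CCC1=C(C)CCCC1(C)C)OS(=O)(=O)C(F)(F)F
F3 | step 3 | 2-(3-methylidenehept-6-en-1-yl)-1,3,3-trimethylcyclohex-1-ene | C=CCCC(=C)CCC1=C(C)CCCC1(C)C
F4 | step 3 | methyl (2E)-2-methyl-6-methylidene-8-(2,6,6-trimethylcyclohex-1-en-1-yl)oct-2-enoate | COC(=O)/C(C)=C/CCC(=C)CCC1=C(C)CCCC1(C)C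
F5 | step 2 | 2-[3-methyl-5-(2,6,6-trimethylcyclohex-1-en-1-yl)pent-2-en-1-yl]-1,3-dioxolane, E/Z mixture | CC(=CCC1OCCO1)CCC2=C(C)CCCC2(C)C
F6 | step 2 | 4-methyl-6-(2,6,6-trimethylcyclohex-1-en-1-yl)hex-3-enal, E/Z mixture | CC(=CCC=O)CCC1=C(C)CCCC1(C)C
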